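**Strategy.** The cyclohexene ring (C1, C10, C11, C12, C13, C14) carries the tertiary carbinol C11 (Me-20) beside oxygenated C12, an α-ketol retron. It is therefore grown from a cyclopentanone (C12, C13, C14, C1, C10) in which C10 is still α to the C12 carbonyl, so that quaternary C1 (asymmetric conjugate addition) and the C9–C10 bond (chelation-controlled aldol with a D-mannitol-derived C4–C9 aldehyde) come from enolate chemistry. An aluminium-mediated α-ketol rearrangement of the derived 1-acetylcyclopentanol then moves C10 from C12 to the acetyl carbon, inserting C11 with its stereocentre and unveiling the C12 ketone. Reformatsky lactonisation and a diene-forming RCM of the ten-membered ring complete the target.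

Key step: step 13

Remark: compounds 1 and 5 are taken as catalogue compounds. All intermediates carry the target numbering: C1 (quaternary, Me-15), C2 (butanoate), C3=C4 (Z), C5 (=C16H2), C6 (Cl), C7 (lactone O), C8 (OH), C9 (OAc), C10 (H), C11 (OH, Me-20), C12 (OAc), C13=C14, C17 (Me-18), C19 (lactone C=O). In this numbering the target is 1S,2S,6S,7R,8R,9S,10S,11S,12R,17R. "α" means the face of the carbocycle opposite to Me-15.

**Step 1**
Reactants: 1 3-(hydroxymethyl)cyclopent-2-en-1-one
Product: 2 3-(TBDPS-oxymethyl)cyclopent-2-en-1-one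
Conditions: TBDPSCl, imidazole, DMF, 0 °C → rt
Reagents that add atoms: tert-butyl(chloro)diphenylsilane, CC(C)(C)[Si](Cl)(c1ccccc1)c1ccccc1
Why: Standard imidazole-mediated silylation of a primary alcohol should install the bulky group that later shields the α face of C1; no stereocentre is formed.

**Step 2**
Reactants: 2 3-(TBDPS-oxymethyl)cyclopent-2-en-1-one
Product: 4 TMS enol ether of (S)-3-methyl-3-(TBDPS-oxymethyl)cyclopentanone (C12=C10), via aluminium enolate 3 (not isolated)
Conditions: Me3Al (3 equiv), Cu(OTf)2 (5 mol %), chiral sulfonate-bridged NHC·Ag(I) complex (2.5 mol %), THF, −78 °C; then TMSOTf, −78 → 0 °C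
Reagents that add atoms: trimethylaluminium, C[Al](C)C; trimethylsilyl trifluoromethanesulfonate, C[Si](C)(C)OS(=O)(=O)C(F)(F)F
Why: NHC–Cu-catalysed enantioselective conjugate addition of Me3Al to a β-substituted cyclopentenone should create quaternary C1 (S) under catalyst control (ligand enantiomer chosen accordingly), and O-silylation of the aluminium enolate should fix the enolate regiochemistry towards C10.

**Step 3**
Reactants: 5 3,4-O-isopropylidene-D-mannitol
Product: 6 3,4-O-isopropylidene-1,2-O-(4-methoxybenzylidene)-D-mannitol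
Conditions: 4-MeOC6H4CH(OMe)2 (1.0 equiv), CSA (cat.), DMF, 50 °C, reduced pressure
Reagents that add atoms: 4-methoxybenzaldehyde dimethyl acetal, COc1ccc(cc1)C(OC)OC
Why: Acid-catalysed transacetalisation should close one terminal 1,2-diol to the dioxolane; the tetraol is C2-symmetric, so mono-protection gives one constitutional isomer (acetal carbon as a mixture, erased in step 6).

**Step 4**
Reactants: 6 3,4-O-isopropylidene-1,2-O-(4-methoxybenzylidene)-D-mannitol
Product: 7 2,3-O-isopropylidene-4,5-O-(4-methoxybenzylidene)-aldehydo-D-arabinose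
Conditions: NaIO4, NaHCO3, CH2Cl2/H2O, 0 °C → rt
Reagents that add atoms: none
Why: Malaprade glycol cleavage of the remaining terminal diol should give the aldehyde that becomes C5, leaving the three stereocentres (future C6, C7, C8) untouched.

**Step 5**
Reactants: 7 2,3-O-isopropylidene-4,5-O-(4-methoxybenzylidene)-aldehydo-D-arabinose
Product: 8 1,2-dideoxy-3,4-O-isopropylidene-5,6-O-(4-methoxybenzylidene)-D-arabino-hex-1-ynitol
Conditions: dimethyl (1-diazo-2-oxopropyl)phosphonate, K2CO3, MeOH, 0 °C → rt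
Reagents that add atoms: dimethyl (1-diazo-2-oxopropyl)phosphonate, CC(=O)C(=[N+]=[N-])P(=O)(OC)OC
Why: Ohira–Bestmann (Seyferth–Gilbert) homologation should convert the aldehyde into the terminal alkyne C5≡C4; the α-centre sits on a trans-dioxolane and so has no driving force to epimerise.

**Step 6**
Reactants: 8 1,2-dideoxy-3,4-O-isopropylidene-5,6-O-(4-methoxybenzylidene)-D-arabino-hex-1-ynitol
Product: 9 1,2-dideoxy-3,4-O-isopropylidene-5-O-(4-methoxybenzyl)-D-arabino-hex-1-ynitol
Conditions: DIBAL-H, CH2Cl2, −78 → 0 °C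
Reagents that add atoms: none
Why: Regioselective reductive opening of the 4-methoxybenzylidene acetal (aluminium on the less hindered primary oxygen) should leave the PMB ether on the secondary oxygen (future O8) and free the primary alcohol (future C9).

**Step 7**
Reactants: 9 1,2-dideoxy-3,4-O-isopropylidene-5-O-(4-methoxybenzyl)-D-arabino-hex-1-ynitol
Product: 10 5,6-dideoxy-3,4-O-isopropylidene-2-O-(4-methoxybenzyl)-aldehydo-D-lyxo-hex-5-ynose
Conditions: Dess–Martin periodinane, NaHCO3, CH2Cl2, 0 °C; used at once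
Reagents that add atoms: none
Why: Dess–Martin oxidation under buffered conditions should give the α-PMB-oxy aldehyde without epimerisation of the adjacent centre.

**Step 8**
Reactants: 4 TMS enol ether of (S)-3-methyl-3-(TBDPS-oxymethyl)cyclopentanone; 10 5,6-dideoxy-3,4-O-isopropylidene-2-O-(4-methoxybenzyl)-aldehydo-D-lyxo-hex-5-ynose
Product: 11 aldol adduct (cyclopentanone with the C9 carbinol chain at C10)
Conditions: 10, MgBr2·OEt2 (3 equiv), CH2Cl2, −78 °C; then 4, −78 → −20 °C
Reagents that add atoms: none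
Why: Chelation-controlled Mukaiyama aldol: the Mg chelate of the α-PMB-oxy aldehyde should be attacked anti to its dioxolane substituent (C9–OH syn to C8–OPMB), the enol ether should react on the face opposite CH2OTBDPS (C9 chain cis to Me-15 at C10), and the chelated open transition state should give the syn relationship C10/C9 needed.

**Step 9**
Reactants: 11 aldol adduct
Product: 12 C9-O-triethylsilyl ether of 11
Conditions: TESOTf, 2,6-lutidine, CH2Cl2, −78 °C
Reagents that add atoms: triethylsilyl trifluoromethanesulfonate, CC[Si](CC)(CC)OS(=O)(=O)C(F)(F)F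
Why: Silylation of the β-hydroxy ketone should block retro-aldol cleavage and mask O9 through the basic and oxidative steps that follow.

**Step 10**
Reactants: 12 C9-O-triethylsilyl ether
Product: 13 C12-ethylidene cyclopentane
Conditions: EtPPh3Br, KHMDS (ylide, 4 equiv), THF, 0 → 45 °C
Reagents that add atoms: ethyltriphenylphosphonium bromide, CC[P+](c1ccccc1)(c1ccccc1)c1ccccc1.[Br-]
Why: Wittig ethylidenation of the α-branched cyclopentanone (the reaction used on 17-keto steroids) should deliver the exocyclic trisubstituted alkene; excess ylide covers reversible acetylide formation, and the alkene geometry is of no consequence.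

**Step 11**
Reactants: 13 C12-ethylidene cyclopentane
Product: 14 C12,C11-diol
Conditions: OsO4 (10 mol %), NMO, acetone/H2O, rt
Reagents that add atoms: osmium tetroxide (catalytic oxygen carrier), O=[Os](=O)(=O)=O; N-methylmorpholine N-oxide, C[N+]1([O-])CCOCC1; water, O
Why: Upjohn syn-dihydroxylation should occur on the α face, away from the C10 side chain and Me-15, placing the tertiary C12–OH α and the two-carbon unit β; the terminal alkyne is much less reactive towards OsO4.

**Step 12**
Reactants: 14 C12,C11-diol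
Product: 15 1-acetylcyclopentanol (tertiary α-ketol, acetyl β, OH α)
Conditions: SO3·pyridine, DMSO, i-Pr2NEt, CH2Cl2, 0 °C
Reagents that add atoms: none
Why: Parikh–Doering oxidation should convert only the secondary carbinol into the methyl ketone without glycol cleavage, removing the undefined C11 centre.

**Step 13**
Reactants: 15 1-acetylcyclopentanol
Product: 16 2-hydroxy-2-methylcyclohexanone (C12 ketone, 11α-OH, 11β-Me)
Conditions: Al(Ot-Bu)3 (2 equiv), toluene, 80 °C
Reagents that add atoms: none
Why: Exchange of the tertiary C12–OH onto aluminium gives a five-membered O–Al–O chelate with the acetyl carbonyl, in which the C12–C10 σ bond is aligned with the carbonyl π* and shifts suprafacially to the acetyl carbon while C12–O becomes the ketone (α-ketol/acyloin rearrangement, the D-homoannulation type known for 17-hydroxy-20-keto steroids). No ring is closed by cyclisation: the cyclopentane (C12, C13, C14, C1, C10) becomes the cyclohexanone by insertion of C11 between C12 and C10, a 1,2-shift ring expansion by one carbon driven by release of cyclopentane strain. C10 migrates with retention, and the new C11 centre is fixed by the syn-chelate: with the acetyl group β and the carbinol oxygen α in 15, the former carbonyl oxygen ends α (11α-OH) and Me-20 β. The selectivity needed is migration of C10 instead of C13; under electron-demanding Lewis-acid activation the secondary, more electron-rich C10 should be the better migrating group than primary C13, and the moderate temperature should keep the reaction under kinetic control so that neither a methyl shift nor reversal intervenes. The saturated C13–C14 bond excludes a competing vinyl migration, and the quaternary C11 later forces dehydrogenation towards C13.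

**Step 14**
Reactants: 16 2-hydroxy-2-methylcyclohexanone
Product: 17 cyclohex-2-enone (C13=C14)
Conditions: IBX·MPO (pre-formed), DMSO, rt
Reagents that add atoms: none
Why: IBX-mediated α,β-dehydrogenation (Nicolaou) can only proceed through the C13 enol because C11 is quaternary, so the C13=C14 enone should form regiospecifically.

**Step 15**
Reactants: 17 cyclohex-2-enone
Product: 18 12α-allylic alcohol (cis-11,12-diol)
Conditions: (S)-Me-CBS (0.5 equiv), catecholborane (4 equiv), toluene, −78 °C; MeOH, aq. NaOH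
Reagents that add atoms: none
Why: Corey–Bakshi–Shibata 1,2-reduction with catecholborane should be reagent-controlled (quaternary C11 as large group, the vinyl side as small group), delivering hydride to the β face to give 12R; catecholborane leaves the alkyne untouched at −78 °C.

**Step 16**
Reactants: 18 12α-allylic alcohol
Product: 19 9,11,12-triol
Conditions: HF·pyridine, pyridine, THF, 0 °C
Reagents that add atoms: none
Why: Buffered HF·pyridine should remove the secondary TES ether selectively in the presence of the TBDPS ether, the acetonide and the PMB ether.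

**Step 17**
Reactants: 19 9,11,12-triol
Product: 20 9,12-diacetate
Conditions: Ac2O, DMAP, pyridine, CH2Cl2, rt
Reagents that add atoms: acetic anhydride, CC(=O)OC(C)=O
Why: DMAP-catalysed acetylation should esterify the two secondary alcohols (C9, C12) and leave the hindered tertiary C11–OH free, installing both acetates of the target.

**Step 18**
Reactants: 20 9,12-diacetate
Product: 21 6,7-diol
Conditions: AcOH/H2O/THF (3:1:1), 45 °C
Reagents that add atoms: none
Why: Mild aqueous acid should hydrolyse the isopropylidene acetal while the acetates, the PMB ether and the TBDPS ether survive.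

**Step 19**
Reactants: 21 6,7-diol
Product: 23 6-chloro-7-ol (propargylic chloride), via cyclic sulfite 22 (not isolated)
Conditions: SOCl2 (1.05 equiv), Et3N, CH2Cl2, −20 °C; concentrate; LiCl, DMF, 70 °C; aq. H2SO4 work-up
Reagents that add atoms: thionyl chloride (atoms retained only in 22), O=S(Cl)Cl; lithium chloride, [Li+].[Cl-]
Why: The threo-1,2-diol should close to the cyclic sulfite, which chloride opens by SN2 at the activated propargylic C6 with inversion (cyclic sulfite opening), so that Cl ends anti to O7 and the C7 hydroxyl alone is set free after loss of SO2.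

**Step 20**
Reactants: 23 6-chloro-7-ol
Product: 24 C7 2-bromopropanoate
Conditions: 2-bromopropanoyl bromide, pyridine, CH2Cl2, −20 °C
Reagents that add atoms: 2-bromopropanoyl bromide, CC(Br)C(Br)=O
Why: Acylation of the only free secondary alcohol should install the Reformatsky donor (C17–C19, Me-18) on O7; the CHBr centre is a mixture that is erased in step 23.

**Step 21**
Reactants: 24 C7 2-bromopropanoate
Product: 25 C8 alcohol
Conditions: DDQ, CH2Cl2/pH 7 buffer, 0 °C
Reagents that add atoms: none
Why: Oxidative cleavage of the PMB ether by DDQ should free O8 without touching esters, halides, alkyne or the isolated ring alkene.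

**Step 22**
Reactants: 25 C8 alcohol
Product: 26 C8 ketone
Conditions: Dess–Martin periodinane, NaHCO3, CH2Cl2, 0 °C; used crude
Reagents that add atoms: none
Why: Buffered Dess–Martin oxidation should give the α,α′-bis(acyloxy) ketone; it is carried on without chromatography because the C7–H is acidic and C6 bears a β-chloride.

**Step 23**
Reactants: 26 C8 ketone
Product: 27 β-hydroxy-γ-lactone (8-OH, 17-Me)
Conditions: Zn dust (TMSCl-activated), THF, 0 °C → rt
Reagents that add atoms: none
Why: Intramolecular Reformatsky reaction: the zinc enolate of the C7 ester should add 5-exo to the C8 ketone with the bulky C9 branch trans to C6 on the forming lactone and the methyl group trans to C9, which gives 8R and 17R; the secondary propargylic chloride inserts zinc far more slowly than the α-bromo ester.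

**Step 24**
Reactants: 27 β-hydroxy-γ-lactone
Product: 28 2-substituted buta-1,3-diene (C5(=C16H2)–C4H=CH2)
Conditions: Grubbs II (10 mol %), ethene (1 atm), toluene, 80 °C
Reagents that add atoms: ethene, C=C
Why: Ethene–alkyne cross enyne metathesis (Mori conditions) should convert the terminal alkyne into the 2-substituted 1,3-diene, creating the C5 exo-methylene and the C4 vinyl terminus in one operation.

**Step 25**
Reactants: 28 2-substituted buta-1,3-diene
Product: 29 primary alcohol at C2
Conditions: HF·pyridine, THF, rt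
Reagents that add atoms: none
Why: Prolonged HF·pyridine treatment should cleave the primary TBDPS ether under non-basic conditions that spare the allylic chloride, the esters and the lactone.

**Step 26**
Reactants: 29 primary alcohol at C2
Product: 30 C2 aldehyde
Conditions: Dess–Martin periodinane, NaHCO3, CH2Cl2, rt
Reagents that add atoms: none
Why: Dess–Martin oxidation should give the neopentyl aldehyde, which has no α-hydrogen and cannot epimerise; the tertiary alcohols are inert.

**Step 27**
Reactants: 30 C2 aldehyde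
Product: 31 (2S)-allylic alcohol
Conditions: divinylzinc (pre-formed, 5 equiv), (−)-DAIB (25 mol %), toluene/THF, 0 °C
Reagents that add atoms: divinylzinc, C=C[Zn]C=C
Why: Amino-alcohol-catalysed asymmetric vinylzinc addition should set C2 under reagent control ((−)-DAIB delivers the group to the face that gives 2S); organozincs tolerate esters, lactone and chloride, and the tertiary alcohols only consume reagent.

**Step 28**
Reactants: 31 (2S)-allylic alcohol
Product: 32 C2 butanoate (RCM triene)
Conditions: (PrCO)2O, DMAP (cat.), Et3N, CH2Cl2, 0 °C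
Reagents that add atoms: butanoic anhydride, CCCC(=O)OC(=O)CCC
Why: Acylation of the only secondary alcohol should install the butanoate; the tertiary C8 and C11 hydroxyls do not react under these conditions.

**Step 29**
Reactants: 32 C2 butanoate
Product: 33 target (CNP0114781.2)
Conditions: Grubbs II (20 mol %), toluene (1 mM), 80 °C, argon sparge
Reagents that add atoms: none
Why: Ring-closing metathesis between the C3 vinyl group and the monosubstituted C4 terminus of the diene should close the ten-membered ring with loss of ethene; ring strain should enforce the Z C3=C4 bond, and the 1,1-disubstituted C5=C16 alkene should stay out of the catalytic cycle.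

**Compound list**

1 | 3-(hydroxymethyl)cyclopent-2-en-1-one | O=C1C=C(CO)CC1 | starting material
2 | 3-{[(tert-butyldiphenylsilyl)oxy]methyl}cyclopent-2-en-1-one | O=C1C=C(CO[Si](c2ccccc2)(c2ccccc2)C(C)(C)C)CC1 | intermediate
3 | dimethylaluminium enolate of (S)-3-methyl-3-(TBDPS-oxymethyl)cyclopentanone (C12=C10) | C[Al](C)OC1=C[C@@](C)(CO[Si](c2ccccc2)(c2ccccc2)C(C)(C)C)CC1 | intermediate
4 | tert-butyl{[(1S)-1-methyl-3-(trimethylsilyloxy)cyclopent-2-en-1-yl]methoxy}diphenylsilane | C[Si](C)(C)OC1=C[C@@](C)(CO[Si](c2ccccc2)(c2ccccc2)C(C)(C)C)CC1 | intermediate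
5 | 3,4-O-isopropylidene-D-mannitol | OC[C@@H](O)[C@H]1OC(C)(C)O[C@@H]1[C@H](O)CO | starting material
6 | 3,4-O-isopropylidene-1,2-O-(4-methoxybenzylidene)-D-mannitol (acetal carbon: both epimers) | COc1ccc(cc1)C1OC[C@@H](O1)[C@H]1OC(C)(C)O[C@@H]1[C@H](O)CO | intermediate
7 | 2,3-O-isopropylidene-4,5-O-(4-methoxybenzylidene)-aldehydo-D-arabinose | COc1ccc(cc1)C1OC[C@@H](O1)[C@H]1OC(C)(C)O[C@@H]1C=O | intermediate
8 | 1,2-dideoxy-3,4-O-isopropylidene-5,6-O-(4-methoxybenzylidene)-D-arabino-hex-1-ynitol | COc1ccc(cc1)C1OC[C@@H](O1)[C@H]1OC(C)(C)O[C@@H]1C#C | intermediate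
9 | 1,2-dideoxy-3,4-O-isopropylidene-5-O-(4-methoxybenzyl)-D-arabino-hex-1-ynitol | OC[C@@H](OCc1ccc(OC)cc1)[C@H]1OC(C)(C)O[C@@H]1C#C | intermediate
10 | 5,6-dideoxy-3,4-O-isopropylidene-2-O-(4-methoxybenzyl)-aldehydo-D-lyxo-hex-5-ynose (C9 aldehyde, 8S, 7S, 6R) | O=C[C@@H](OCc1ccc(OC)cc1)[C@H]1OC(C)(C)O[C@@H]1C#C | intermediate
11 | aldol adduct: cyclopentanone (C12=O) with Me-15 and CH2OTBDPS at C1; at C10, cis to Me-15, the chain C9H(OH)–C8H(OPMB)–C7/C6 acetonide–C≡CH; C9–OH syn to C8–OPMB | O=C1CC[C@](C)(CO[Si](c2ccccc2)(c2ccccc2)C(C)(C)C)[C@H]1[C@H](O)[C@@H](OCc2ccc(OC)cc2)[C@H]2OC(C)(C)O[C@@H]2C#C | intermediate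
12 | C9-O-TES ether of 11 | O=C1CC[C@](C)(CO[Si](c2ccccc2)(c2ccccc2)C(C)(C)C)[C@H]1[C@H](O[Si](CC)(CC)CC)[C@@H](OCc2ccc(OC)cc2)[C@H]2OC(C)(C)O[C@@H]2C#C | intermediate
13 | C12-ethylidene analogue of 12 (E/Z mixture; geometry not defined, both isomers serve) | CC=C1CC[C@](C)(CO[Si](c2ccccc2)(c2ccccc2)C(C)(C)C)[C@H]1[C@H](O[Si](CC)(CC)CC)[C@@H](OCc2ccc(OC)cc2)[C@H]2OC(C)(C)O[C@@H]2C#C | intermediate
14 | diol: tertiary C12–OH (α) and 1-hydroxyethyl group (β) on the cyclopentane (secondary carbinol centre follows the alkene geometry, erased in step 12) | CC(O)[C@@]1(O)CC[C@](C)(CO[Si](c2ccccc2)(c2ccccc2)C(C)(C)C)[C@H]1[C@H](O[Si](CC)(CC)CC)[C@@H](OCc2ccc(OC)cc2)[C@H]2OC(C)(C)O[C@@H]2C#C | intermediate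
15 | α-ketol: 1-acetylcyclopentan-1-ol, acetyl β (cis to the C10 chain), OH α | CC(=O)[C@@]1(O)CC[C@](C)(CO[Si](c2ccccc2)(c2ccccc2)C(C)(C)C)[C@H]1[C@H](O[Si](CC)(CC)CC)[C@@H](OCc2ccc(OC)cc2)[C@H]2OC(C)(C)O[C@@H]2C#C | intermediate
16 | ring-expanded ketol: cyclohexanone (C12=O) with C11(OH α)(Me-20 β), C10 chain β, C1 (Me-15 β, CH2OTBDPS α) | O=C1CC[C@](C)(CO[Si](c2ccccc2)(c2ccccc2)C(C)(C)C)[C@@H]([C@H](O[Si](CC)(CC)CC)[C@@H](OCc2ccc(OC)cc2)[C@H]2OC(C)(C)O[C@@H]2C#C)[C@]1(C)O | intermediate
17 | C13=C14 enone of 16 | O=C1C=C[C@](C)(CO[Si](c2ccccc2)(c2ccccc2)C(C)(C)C)[C@@H]([C@H](O[Si](CC)(CC)CC)[C@@H](OCc2ccc(OC)cc2)[C@H]2OC(C)(C)O[C@@H]2C#C)[C@]1(C)O | intermediate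
18 | 12α-allylic alcohol (12R; cis to 11-OH) | O[C@@H]1C=C[C@](C)(CO[Si](c2ccccc2)(c2ccccc2)C(C)(C)C)[C@@H]([C@H](O[Si](CC)(CC)CC)[C@@H](OCc2ccc(OC)cc2)[C@H]2OC(C)(C)O[C@@H]2C#C)[C@]1(C)O | intermediate
19 | 9,11,12-triol (TES removed) | O[C@@H]1C=C[C@](C)(CO[Si](c2ccccc2)(c2ccccc2)C(C)(C)C)[C@@H]([C@H](O)[C@@H](OCc2ccc(OC)cc2)[C@H]2OC(C)(C)O[C@@H]2C#C)[C@]1(C)O | intermediate
20 | 9,12-diacetate, 11-OH free | CC(=O)O[C@@H]1C=C[C@](C)(CO[Si](c2ccccc2)(c2ccccc2)C(C)(C)C)[C@@H]([C@H](OC(C)=O)[C@@H](OCc2ccc(OC)cc2)[C@H]2OC(C)(C)O[C@@H]2C#C)[C@]1(C)O | intermediate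
21 | 6,7-diol (threo) of 20 | CC(=O)O[C@@H]1C=C[C@](C)(CO[Si](c2ccccc2)(c2ccccc2)C(C)(C)C)[C@@H]([C@H](OC(C)=O)[C@@H](OCc2ccc(OC)cc2)[C@@H](O)[C@H](O)C#C)[C@]1(C)O | intermediate
22 | 6,7-cyclic sulfite of 21 (sulfur epimers) | CC(=O)O[C@@H]1C=C[C@](C)(CO[Si](c2ccccc2)(c2ccccc2)C(C)(C)C)[C@@H]([C@H](OC(C)=O)[C@@H](OCc2ccc(OC)cc2)[C@H]2OS(=O)O[C@@H]2C#C)[C@]1(C)O | intermediate
23 | 6-chloro-7-ol (6S, Cl anti to O7) | CC(=O)O[C@@H]1C=C[C@](C)(CO[Si](c2ccccc2)(c2ccccc2)C(C)(C)C)[C@@H]([C@H](OC(C)=O)[C@@H](OCc2ccc(OC)cc2)[C@@H](O)[C@@H](Cl)C#C)[C@]1(C)O | intermediate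
24 | C7 2-bromopropanoate of 23 (CHBr epimers) | CC(=O)O[C@@H]1C=C[C@](C)(CO[Si](c2ccccc2)(c2ccccc2)C(C)(C)C)[C@@H]([C@H](OC(C)=O)[C@@H](OCc2ccc(OC)cc2)[C@@H](OC(=O)C(C)Br)[C@@H](Cl)C#C)[C@]1(C)O | intermediate
25 | C8 alcohol (PMB removed) | CC(=O)O[C@@H]1C=C[C@](C)(CO[Si](c2ccccc2)(c2ccccc2)C(C)(C)C)[C@@H]([C@H](OC(C)=O)[C@@H](O)[C@@H](OC(=O)C(C)Br)[C@@H](Cl)C#C)[C@]1(C)O | intermediate
26 | C8 ketone | CC(=O)O[C@@H]1C=C[C@](C)(CO[Si](c2ccccc2)(c2ccccc2)C(C)(C)C)[C@@H]([C@H](OC(C)=O)C(=O)[C@@H](OC(=O)C(C)Br)[C@@H](Cl)C#C)[C@]1(C)O | intermediate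
27 | γ-lactone (C7–O–C19(=O)–C17–C8) with 8-OH and 17-Me cis, C6–Cl, terminal alkyne, C2–OTBDPS | CC(=O)O[C@@H]1C=C[C@](C)(CO[Si](c2ccccc2)(c2ccccc2)C(C)(C)C)[C@@H]([C@H](OC(C)=O)[C@]2(O)[C@@H](C)C(=O)O[C@H]2[C@@H](Cl)C#C)[C@]1(C)O | intermediate
28 | 2-substituted buta-1,3-diene C5(=CH2)–CH=CH2 in place of the alkyne of 27 | CC(=O)O[C@@H]1C=C[C@](C)(CO[Si](c2ccccc2)(c2ccccc2)C(C)(C)C)[C@@H]([C@H](OC(C)=O)[C@]2(O)[C@@H](C)C(=O)O[C@H]2[C@@H](Cl)C(=C)C=C)[C@]1(C)O | intermediate
29 | primary alcohol at C2 (TBDPS removed) | CC(=O)O[C@@H]1C=C[C@](C)(CO)[C@@H]([C@H](OC(C)=O)[C@]2(O)[C@@H](C)C(=O)O[C@H]2[C@@H](Cl)C(=C)C=C)[C@]1(C)O | intermediate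
30 | C2 aldehyde on quaternary C1 | CC(=O)O[C@@H]1C=C[C@](C)(C=O)[C@@H]([C@H](OC(C)=O)[C@]2(O)[C@@H](C)C(=O)O[C@H]2[C@@H](Cl)C(=C)C=C)[C@]1(C)O | intermediate
31 | (2S)-allylic alcohol (C2–OH, C3 vinyl) | CC(=O)O[C@@H]1C=C[C@](C)([C@@H](O)C=C)[C@@H]([C@H](OC(C)=O)[C@]2(O)[C@@H](C)C(=O)O[C@H]2[C@@H](Cl)C(=C)C=C)[C@]1(C)O | intermediate
32 | C2 butanoate of 31 (triene for RCM) | CC(=O)O[C@@H]1C=C[C@](C)([C@@H](OC(=O)CCC)C=C)[C@@H]([C@H](OC(C)=O)[C@]2(O)[C@@H](C)C(=O)O[C@H]2[C@@H](Cl)C(=C)C=C)[C@]1(C)O | intermediate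
33 | CNP0114781.2: (1S,2S,3Z,6S,7R,8R,9S,10S,11S,12R,17R) 2-butanoyloxy-9,12-diacetoxy-6-chloro-8,11-dihydroxy-3,5(16),13-triene 7,19-lactone (target numbering) | C=C1/C=C\[C@H](OC(=O)CCC)[C@@]2(C)C=C[C@@H](OC(C)=O)[C@@](C)(O)[C@@H]2[C@H](OC(C)=O)[C@]2(O)[C@@H](C)C(=O)O[C@H]2[C@H]1Cl | target

**Totals.** 29 steps in all. Longest linear sequence: 27 steps (from 5: steps 3–7, then 8–29).

**Steps most likely to fail**

1. Step 13 (key step). The 1,2-shift may follow the wrong ring bond (C13 instead of C10), or the ketol may equilibrate further by a methyl shift under Lewis-acid activation. Fallback through the oxy-anion manifold, setting out from 12 and returning at 16: 1-ethoxyvinyllithium/CeCl3 (THF, −78 °C) should add to the C12 ketone from the α face, anti to the C10 side chain, to give the 1-ethoxyvinyl carbinol F1. Hydrolysis of the enol ether (oxalic acid, wet silica) gives the C12-epimeric α-ketol F2 (acetyl α, OH β). Its potassium alkoxide (KH, 18-crown-6, THF, 0 °C) cannot chelate and should rearrange through the dipole-opposed anti conformer, which from this epimer leads to the same 11α-OH/11β-Me ketol 16 (base-mediated acyloin rearrangement).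

2. Step 8. π-Facial discrimination on the enol ether by the quaternary C1 (CH2OTBDPS against CH3), or the relative topicity of the open transition state, may be poor. C9 remains fixed by the chelate, so attack on the wrong enol ether face gives the C10 epimer. Fallback by thermodynamic instead of kinetic control, setting out from 4 and 10 and returning at 12: the same chelated addition is accepted as it comes and gives the C10-epimeric aldol F3, which is silylated (TESOTf, 2,6-lutidine) to the C10-epimeric TES ether F4. The C10 centre, α to the ketone, is then equilibrated (DBU, toluene, rt) to 12, in which the side chain is trans to the larger CH2OTBDPS group.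

3. Step 29. Ring closure may lose to oligomerisation, or the ruthenium vinyl-alkylidene formed on the diene may stall or engage the 1,1-disubstituted alkene. Fallback by ring-closing enyne metathesis, setting out from 27 and returning at 33: the alkyne is kept while C2 is elaborated. HF·pyridine gives the alkynyl primary alcohol F5, Dess–Martin oxidation the alkynyl aldehyde F6, divinylzinc/(−)-DAIB the alkynyl (2S)-allylic alcohol F7, and butanoic anhydride/DMAP the alkynyl butanoate F8. Grubbs II under ethene in dilute toluene at 80 °C should then close the ten-membered ring in the endo mode, forming C3=C4 and the C5 exo-methylene in one event to give 33.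

**Further compounds**

F1 | step 13 | 1-ethoxyvinyl carbinol from 12 (C-substituent α, OH β at C12) | C=C(OCC)[C@]1(O)CC[C@](C)(CO[Si](c2ccccc2)(c2ccccc2)C(C)(C)C)[C@H]1[C@H](O[Si](CC)(CC)CC)[C@@H](OCc2ccc(OC)cc2)[C@H]2OC(C)(C)O[C@@H]2C#C
F2 | step 13 | C12-epimeric α-ketol (acetyl α, OH β) | CC(=O)[C@]1(O)CC[C@](C)(CO[Si](c2ccccc2)(c2ccccc2)C(C)(C)C)[C@H]1[C@H](O[Si](CC)(CC)CC)[C@@H](OCc2ccc(OC)cc2)[C@H]2OC(C)(C)O[C@@H]2C#C
F3 | step 8 | C10-epimeric aldol adduct | O=C1CC[C@](C)(CO[Si](c2ccccc2)(c2ccccc2)C(C)(C)C)[C@@H]1[C@H](O)[C@@H](OCc2ccc(OC)cc2)[C@H]2OC(C)(C)O[C@@H]2C#C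
F4 | step 8 | C10-epimeric TES ether | O=C1CC[C@](C)(CO[Si](c2ccccc2)(c2ccccc2)C(C)(C)C)[C@@H]1[C@H](O[Si](CC)(CC)CC)[C@@H](OCc2ccc(OC)cc2)[C@H]2OC(C)(C)O[C@@H]2C#C
F5 | step 29 | alkynyl primary alcohol (27 without TBDPS) | CC(=O)O[C@@H]1C=C[C@](C)(CO)[C@@H]([C@H](OC(C)=O)[C@]2(O)[C@@H](C)C(=O)O[C@H]2[C@@H](Cl)C#C)[C@]1(C)O
F6 | step 29 | alkynyl C2 aldehyde | CC(=O)O[C@@H]1C=C[C@](C)(C=O)[C@@H]([C@H](OC(C)=O)[C@]2(O)[C@@H](C)C(=O)O[C@H]2[C@@H](Cl)C#C)[C@]1(C)O
F7 | step 29 | alkynyl (2S)-allylic alcohol | CC(=O)O[C@@H]1C=C[C@](C)([C@@H](O)C=C)[C@@H]([C@H](OC(C)=O)[C@]2(O)[C@@H](C)C(=O)O[C@H]2[C@@H](Cl)C#C)[C@]1(C)O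
F8 | step 29 | alkynyl C2 butanoate (enyne for ring closure) | CC(=O)O[C@@H]1C=C[C@](C)([C@@H](OC(=O)CCC)C=C)[C@@H]([C@H](OC(C)=O)[C@]2(O)[C@@H](C)C(=O)O[C@H]2[C@@H](Cl)C#C)[C@]1(C)O
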